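The chalcone is cut at the C(=O)–Cα bond instead of Cα=Cβ. Ring A carries C5–OH next to the C6 carbonyl (chromene numbering), a salicyl pair that can chelate rhodium. The key step therefore adds the formyl C–H of 5-hydroxy-7-methoxy-2,2-dimethyl-2H-chromene-6-carbaldehyde syn across 4-ethynylanisole (Rh-catalysed hydroacylation). In one acid-free operation with only catalytic base it joins the two halves, makes the aryl ketone flanked by OH and OMe and sets the E-alkene, with full atom economy. The precursor, a chromene salicylaldehyde with the 2H-pyran already fused at C4a/C8a, comes in one step from a commercial benzaldehyde and prenal.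

Key step: step 2

Remark: The target has no stereocentre, so "single enantiomer" reduces to the E-configured enone, which the key step must set; 2,4-dihydroxy-6-methoxybenzaldehyde (1) is taken as a catalogue compound.

Step 1
Reactants: 1 2,4-dihydroxy-6-methoxybenzaldehyde; 2 3-methylbut-2-enal (prenal)
Product: 5 5-hydroxy-7-methoxy-2,2-dimethyl-2H-chromene-6-carbaldehyde, via benzylic alcohol adduct 3 (not isolated), via ortho-quinone methide 4 (not isolated)
Conditions: 2 (2 equiv), pyridine, 120 °C
Reagents that add atoms: none
Why: Knoevenagel-type condensation of a resorcinol with an enal followed by oxa-6π electrocyclisation (formal [3+3] chromene annulation): the non-chelated 4-OH is the acidic phenol, its phenoxide should attack prenal through C3 to give 3, loss of water across C3/O4 gives 4, and 4 closes onto the C4 oxygen while the 2-OH stays locked in its hydrogen bond to the formyl group, which also keeps the aldehyde unreactive.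

Step 2
Reactants: 5 5-hydroxy-7-methoxy-2,2-dimethyl-2H-chromene-6-carbaldehyde; 6 4-ethynylanisole
Product: 7 (E)-1-(5-hydroxy-7-methoxy-2,2-dimethyl-2H-chromen-6-yl)-3-(4-methoxyphenyl)prop-2-en-1-one
Conditions: 6 (2 equiv, slow addition), [RhCl(cod)]2 (2.5 mol %), dppf (5 mol %), Na2CO3 (5 mol %), toluene, 110 °C, argon
Reagents that add atoms: none
Why: The phenoxide of 5 binds Rh(I), and chelation-assisted oxidative addition of the formyl C–H gives a five-membered O,C-acylrhodium(III) hydride; the alkyne inserts into Rh–H with rhodium at the unhindered terminal carbon, and C–C reductive elimination releases the enone and Rh(I). The closest known reaction type is the Rh/diphosphine-catalysed intermolecular hydroacylation of alkynes with salicylaldehydes to 2-alkenoylphenols. No ring is closed and no stereocentre is formed; the E double bond follows from syn addition of acyl and H across the triple bond, which places the acyl and aryl groups trans. The step needs linear over branched addition, alkyne over the chromene C3=C4 alkene, no decarbonylation and no oxa-Michael closure to a flavanone. The steric bias of the terminal alkyne and the wide-bite-angle ligand should favour the linear enone, the C3=C4 alkene is cis-disubstituted and remote from the chelate, the O,C-chelate from C5–O disfavours CO loss, and the strong C5–OH···O=C hydrogen bond together with only catalytic carbonate should keep the chalcone open. The C7–OMe does not compete for rhodium, and the acid-sensitive 2H-pyran sees neither acid nor strong base.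

Compound list
1 | 2,4-dihydroxy-6-methoxybenzaldehyde | COc1cc(O)cc(O)c1C=O | starting material
2 | 3-methylbut-2-enal (prenal) | CC(C)=CC=O | starting material
3 | 2,4-dihydroxy-3-(1-hydroxy-3-methylbut-2-en-1-yl)-6-methoxybenzaldehyde (benzylic alcohol adduct, racemic) | COc1cc(O)c(C(O)C=C(C)C)c(O)c1C=O | intermediate
4 | 2-hydroxy-6-methoxy-3-(3-methylbut-2-en-1-ylidene)-4-oxocyclohexa-1,5-diene-1-carbaldehyde (ortho-quinone methide) | O=CC1=C(O)C(=CC=C(C)C)C(=O)C=C1OC | intermediate
5 | 5-hydroxy-7-methoxy-2,2-dimethyl-2H-chromene-6-carbaldehyde | COc1cc2c(c(O)c1C=O)C=CC(C)(C)O2 | intermediate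
6 | 4-ethynylanisole (1-ethynyl-4-methoxybenzene) | COc1ccc(C#C)cc1 | starting material
7 | (E)-1-(5-hydroxy-7-methoxy-2,2-dimethyl-2H-chromen-6-yl)-3-(4-methoxyphenyl)prop-2-en-1-one | COc1ccc(/C=C/C(=O)c2c(OC)cc3c(c2O)C=CC(C)(C)O3)cc1 | target

Total step count: 2. Longest linear sequence: 2 steps.

Steps most likely to fail (the route has only two steps, so both are ranked)

1. Step 2 (key step). What may go wrong: hydrometalation of the terminal alkyne in the opposite sense, so that the acyl group is delivered to the aryl-bearing carbon and the branched 2-aryl enone forms; loss of CO from the acylrhodium hydride; rhodium-mediated oligomerisation of the alkyne; or base-induced oxa-Michael closure of the product to a flavanone. Fallback: the same C(=O)–Cα bond is made in two stoichiometric operations. Starting from 5, addition of (E)-2-(4-methoxyphenyl)vinylmagnesium bromide (3 equiv, prepared from (E)-1-(2-bromovinyl)-4-methoxybenzene and Mg; the first equivalent is consumed by the phenol) in THF at −20 °C should give racemic (E)-6-[1-hydroxy-3-(4-methoxyphenyl)prop-2-en-1-yl]-7-methoxy-2,2-dimethyl-2H-chromen-5-ol F1. This acid-labile ortho-hydroxy allylic alcohol is worked up at neutral pH (aqueous NH4Cl) and oxidised at once with activated MnO2 in CH2Cl2 at room temperature. That should return the route at 7, with the E geometry carried over from the vinyl bromide.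

2. Step 1. What may go wrong: attack of prenal at C5 instead of C3 of 1, ring closure through the chelated 2-OH instead of the 4-OH, or self-condensation of prenal under the basic conditions. Fallback: the ring oxygen is fixed before the C–C bond is made. Starting from 1, alkylation of the more acidic, non-chelated 4-OH with 3-chloro-3-methylbut-1-yne (K2CO3, KI, cat. CuI, acetone, reflux) should give 2-hydroxy-6-methoxy-4-[(2-methylbut-3-yn-2-yl)oxy]benzaldehyde F2. Heating F2 in N,N-diethylaniline at 180 °C should trigger aryl propargyl ether Claisen rearrangement to C3 (favoured by the bond fixation of the chelated salicylaldehyde), then enolisation, [1,5]-H shift and oxa-6π electrocyclisation, returning the route at 5.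

Further compounds
F1 | step 2 | (E)-6-[1-hydroxy-3-(4-methoxyphenyl)prop-2-en-1-yl]-7-methoxy-2,2-dimethyl-2H-chromen-5-ol (racemic) | COc1ccc(/C=C/C(O)c2c(OC)cc3c(c2O)C=CC(C)(C)O3)cc1
F2 | step 1 | 2-hydroxy-6-methoxy-4-[(2-methylbut-3-yn-2-yl)oxy]benzaldehyde | COc1cc(OC(C)(C)C#C)cc(O)c1C=O
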